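Its constants are made up.

6.9 h was the half-life of the initiator by its own decay alone, shorter than the 30 h of this flask, so I asked whether its chains could die before the starting material was used.

    2 second chain carrier → ended chains B (k1 = 6 × 10⁸ L mol⁻¹ s⁻¹)
    crystals ⇌ by-product, rate k2*(cs2 - [by-product]) while solid is left; crystals form when [by-product] > cs2 (cs2 = 0.46 M, k2 = 1.4 × 10⁻⁴ s⁻¹)
    partner + by-product ⇌ idle adduct, settled at all times (K3 = 0.38 L mol⁻¹)
    starting material + initiating radical → capped initiator + first chain carrier (k4 = 20000 L mol⁻¹ s⁻¹)
    2 first chain carrier → ended chains A (k5 = 4.9 × 10⁷ L mol⁻¹ s⁻¹)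
    partner + first chain carrier → target + second chain carrier (k6 = 720 L mol⁻¹ s⁻¹)
    starting material + second chain carrier → by-product + first chain carrier (k7 = 1400 L mol⁻¹ s⁻¹)
    initiator → 2 initiating radical (k8 = 2.8 × 10⁻⁵ s⁻¹)

starting material 1.3 M; partner 0.950 equiv; initiator 2.5 mol%; time 30 h

- part of the starting material that has reacted at 30 h
- share of the unused partner that is free and not bound as idle adduct, at 30 h

I turned the question round: what would the numbers need for half the starting material to outlast the initiator? I took the carriers at steady state, each made as fast as it ended. S is starting material, F free partner, I initiator and N its charge; d is the initiator's decay constant; u and v are the constants of the two chain steps (partner + first carrier, starting material + second carrier); a and b are those of the first and second carriers' endings. With q = S/F held fixed: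

rate = √(d·I)·S/G, where G = √(b/(v·v) + a·q·q/(u·u))

ln(charged S/S) = Λ·w, where Λ = 2·√(N/d)/G and w = 1 − exp(−d·t/2)

Λ is the reach, the logarithm of the turnover that the whole initiator charge can buy. The partner charge could make more by-product than its solubility 0.46 M, so I held by-product there. That binds partner by a factor 1.17, which gives a free share of 85.1 %. Then q was 1.24 and the reach was 3.21. The opposite outcome needed a reach below 0.693, and this flask stood higher, by a factor 4.63. With w = 0.780, I reckoned c = 91.8 %.

The forecast gave 91.3 % (89.5 % to 93 %) and 84.9 % (84.3 % to 85.3 %). Its grounds began with “Radicals are in steady state”, and it stepped by hand where I held q fixed.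

The simulation of this flask gave 91.8 % and 84.9 %, both inside the forecast's ranges. In the neighbour flask with 6.2 mol% of initiator, the reach grew with the root of the charge to 5.05. With the same w, that gave 98.1 %. That neighbour flask itself reached 99.4 %, with 94.3 % as target.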